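Ring A is disconnected at N1–C7a and C3–C3a. Its C4 nitrogen lies para to C7–OMe, while N1 sits on C7a, ortho to C7 and meta to C4: the pattern left when a para-anisidine, oxidized to its quinone imine ketal, accepts an amine beta to C=N. One flask thus oxidizes a diarylamine, adds aminoacetaldehyde dimethyl acetal and closes the pyrrole of ring A. The precursor is 4-bromo-N-(4-methoxyphenyl)aniline carrying an extra ortho 2,2-dibromoethenyl spectator; after bromination at C3 and C5 (directed by the diarylamine N–H) this group closes ring B as a 2-bromoindole, so C2'–Br, C3' and the N1'–C2' bond need no separate construction.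

Key step: step 4

Remark: the target has no stereocentre; its SMILES fixes no configuration for the hindered C4–N1' axis, so this axis is formed without control (as a racemate if rotation is slow).

Remark on design: the dibromoethenyl group is inert in the key step and fixes in advance on which aryl ring ring B will close; an indolization on the diarylamine nitrogen, which would have to choose between two rings and would give C2'–Br only indirectly, is avoided.

Step 1
Reactants: 1 5-bromo-2-nitrobenzaldehyde
Product: 2 4-bromo-2-(2,2-dibromoethenyl)-1-nitrobenzene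
Conditions: CBr4, PPh3, CH2Cl2, 0 °C
Reagents that add atoms: carbon tetrabromide, BrC(Br)(Br)Br
Why: Ramirez dibromoolefination (Wittig reaction of Ph3P=CBr2 generated from PPh3 and CBr4) works best on electron-poor aromatic aldehydes such as this ortho-nitrobenzaldehyde, and the nitro group and the aryl bromide are inert to the ylide.

Step 2
Reactants: 2 4-bromo-2-(2,2-dibromoethenyl)-1-nitrobenzene
Product: 3 4-bromo-2-(2,2-dibromoethenyl)aniline
Conditions: Fe powder, AcOH, EtOH, 80 °C
Reagents that add atoms: none
Why: Béchamp-type dissolving-metal reduction transfers electrons to the nitro group only, so the aryl and vinyl C–Br bonds, which a hydrogenation catalyst would cleave, are kept.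

Step 3
Reactants: 3 4-bromo-2-(2,2-dibromoethenyl)aniline; 4 4-methoxyphenylboronic acid
Product: 5 4-bromo-2-(2,2-dibromoethenyl)-N-(4-methoxyphenyl)aniline
Conditions: Cu(OAc)2 (20 mol %), myristic acid, 2,6-lutidine, toluene, air, 40 °C
Reagents that add atoms: none
Why: Chan–Lam N-arylation couples the aniline N–H with the electron-rich arylboronic acid through a Cu(OAc)2/air oxidative cycle that involves no oxidative addition to carbon–halogen bonds, so all three bromines survive, and the ortho substituent holds the reaction at the diarylamine stage.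

Step 4
Reactants: 5 4-bromo-2-(2,2-dibromoethenyl)-N-(4-methoxyphenyl)aniline; 6 aminoacetaldehyde dimethyl acetal (2,2-dimethoxyethanamine)
Product: 11 N-[4-bromo-2-(2,2-dibromoethenyl)phenyl]-7-methoxy-1H-indol-4-amine, via quinone imine ketal 7 (not isolated), via amino acetal 8 (not isolated), via trifluoroacetamide 9 (not isolated), via 1-trifluoroacetylindole 10 (not isolated)
Conditions: PhI(OAc)2 (1.05 equiv), MeOH, 0 °C; then 6 (4 equiv), 0 °C to rt; evaporate, wash out excess 6 (H2O/CH2Cl2); (CF3CO)2O (1.2 equiv), CH2Cl2, 0 °C, then CF3CO2H, rt, dilute; evaporate with toluene; K2CO3 (cat.), MeOH, rt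
Reagents that add atoms: methanol, CO (one methoxy group of ketal 7; one of the two ketal methoxy groups is kept in 11); trifluoroacetic anhydride, O=C(OC(=O)C(F)(F)F)C(F)(F)F (trifluoroacetyl group of 9 and 10 only, removed before 11)
Why: Proposed new method: PhI(OAc)2 removes two electrons from the anisidine ring of 5 and methanol traps the resulting cation at the methoxy-bearing carbon to give ketal 7 (benzidine-type coupling is closed off because bromine occupies the para position of the other ring); in the basic medium kept by excess 6 the ketal is not ionized, so the primary amine adds aza-Michael fashion to the ring carbon beta to C=N and loss of methanol rearomatizes to 8, which forms N1–C7a. (CF3CO)2O then caps the more nucleophilic alkyl aryl nitrogen, and CF3CO2H ionizes the acetal of 9 to an oxocarbenium ion that C3a attacks in a five-membered Friedel–Crafts closure (5-exo-trig at the oxocarbenium carbon, the arene bond endocyclic), forming C3–C3a; loss of methanol aromatizes the pyrrole and K2CO3 in methanol cleaves the labile N1 trifluoroacetyl group of 10. The closest known reactions are conjugate additions of nucleophiles to N-acyl and N-sulfonyl quinone imine ketals obtained with PhI(OAc)2 in methanol and the Nordlander cyclization of N-trifluoroacetyl anilinoacetaldehyde acetals to indoles; the N-aryl ketal, the amine nucleophile and the telescoping are new. No stereocenter is formed. The addition needs attack beta rather than alpha to C=N or at the imine carbon, which the non-acidic medium and the irreversible aromatization favour, and it needs no choice between the two beta carbons because the ketal is symmetric; the closure needs no regiocontrol either, since the arm on N1 can reach only C3a (C7 carries OMe), a position further activated by the free, weakly basic diarylamine nitrogen ortho to it.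

Step 5
Reactants: 11 N-[4-bromo-2-(2,2-dibromoethenyl)phenyl]-7-methoxy-1H-indol-4-amine
Product: 12 3,5-dibromo-N-[4-bromo-2-(2,2-dibromoethenyl)phenyl]-7-methoxy-1H-indol-4-amine
Conditions: NBS (2.0 equiv), THF, −78 to 0 °C, dark
Reagents that add atoms: N-bromosuccinimide, O=C1CCC(=O)N1Br
Why: Electrophilic aromatic substitution with NBS should occur first at C3, the most nucleophilic carbon of the indole, and then at C5, the only free position ortho to the strongly activating diarylamine N–H on the electron-rich ring A (para to it, C7 carries OMe), whereas the other aryl ring is deactivated by bromine and the dibromoethenyl group.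

Step 6
Reactants: 12 3,5-dibromo-N-[4-bromo-2-(2,2-dibromoethenyl)phenyl]-7-methoxy-1H-indol-4-amine
Product: 13 3,5-dibromo-4-(2,5-dibromo-1H-indol-1-yl)-7-methoxy-1H-indole (target)
Conditions: Pd(P(t-Bu)3)2 (5 mol %), K3PO4, toluene, 100 °C
Reagents that add atoms: none
Why: Intramolecular Buchwald–Hartwig vinyl amination of a gem-dibromoolefin: zerovalent palladium inserts into a vinylic C–Br bond much faster than into aryl or indolyl C–Br bonds, the diarylamide forms with K3PO4 and C–N reductive elimination closes the five-membered ring (N1'–C2'), the second vinylic bromine remaining as C2'–Br, while the bulky P(t-Bu)3 ligand makes oxidative addition to the C–Br bonds of the product reversible.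

Compound list
1 | 5-bromo-2-nitrobenzaldehyde | O=Cc1cc(Br)ccc1[N+](=O)[O-] | starting material
2 | 4-bromo-2-(2,2-dibromoethenyl)-1-nitrobenzene | O=[N+]([O-])c1ccc(Br)cc1C=C(Br)Br | intermediate
3 | 4-bromo-2-(2,2-dibromoethenyl)aniline | Nc1ccc(Br)cc1C=C(Br)Br | intermediate
4 | 4-methoxyphenylboronic acid | COc1ccc(B(O)O)cc1 | starting material
5 | 4-bromo-2-(2,2-dibromoethenyl)-N-(4-methoxyphenyl)aniline | COc1ccc(Nc2ccc(Br)cc2C=C(Br)Br)cc1 | intermediate
6 | aminoacetaldehyde dimethyl acetal (2,2-dimethoxyethanamine) | NCC(OC)OC | starting material
7 | N-[4-bromo-2-(2,2-dibromoethenyl)phenyl]-4,4-dimethoxycyclohexa-2,5-dien-1-imine | COC1(OC)C=CC(=Nc2ccc(Br)cc2C=C(Br)Br)C=C1 | intermediate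
8 | N1-[4-bromo-2-(2,2-dibromoethenyl)phenyl]-N3-(2,2-dimethoxyethyl)-4-methoxybenzene-1,3-diamine | COc1ccc(Nc2ccc(Br)cc2C=C(Br)Br)cc1NCC(OC)OC | intermediate
9 | N-(5-{[4-bromo-2-(2,2-dibromoethenyl)phenyl]amino}-2-methoxyphenyl)-N-(2,2-dimethoxyethyl)-2,2,2-trifluoroacetamide | COc1ccc(Nc2ccc(Br)cc2C=C(Br)Br)cc1N(CC(OC)OC)C(=O)C(F)(F)F | intermediate
10 | 1-(4-{[4-bromo-2-(2,2-dibromoethenyl)phenyl]amino}-7-methoxy-1H-indol-1-yl)-2,2,2-trifluoroethan-1-one | COc1ccc(Nc2ccc(Br)cc2C=C(Br)Br)c2ccn(C(=O)C(F)(F)F)c12 | intermediate
11 | N-[4-bromo-2-(2,2-dibromoethenyl)phenyl]-7-methoxy-1H-indol-4-amine | COc1ccc(Nc2ccc(Br)cc2C=C(Br)Br)c2cc[nH]c12 | intermediate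
12 | 3,5-dibromo-N-[4-bromo-2-(2,2-dibromoethenyl)phenyl]-7-methoxy-1H-indol-4-amine | COc1cc(Br)c(Nc2ccc(Br)cc2C=C(Br)Br)c2c(Br)c[nH]c12 | intermediate
13 | 3,5-dibromo-4-(2,5-dibromo-1H-indol-1-yl)-7-methoxy-1H-indole | COc1cc(Br)c(-n2c(Br)cc3cc(Br)ccc32)c2c(Br)c[nH]c12 | target

Total step count: 6
Longest linear sequence: 6 steps (1 → 2 → 3 → 5 → 11 → 12 → 13)

Steps most likely to fail

Step 4 (Proposed new method). What may go wrong:
- the amine may attack the imine carbon and exchange the arylamine;
- it may attack alpha to C=N if the ketal ionizes;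
- residual oxidant may over-oxidize the electron-rich diamine;
- the oxocarbenium ion may alkylate the nascent indole intermolecularly during ring closure.

Fallback by known chemistry, setting out from aniline 3 and returning to the route at 11: commercial 4-bromo-7-methoxy-1H-indole F1 undergoes Miyaura borylation (B2pin2, Pd(dppf)Cl2, KOAc, dioxane, 90 °C) to 7-methoxy-4-(4,4,5,5-tetramethyl-1,3,2-dioxaborolan-2-yl)-1H-indole F2. Chan–Lam coupling of F2 with 3 (Cu(OAc)2, B(OH)3, MeCN, air, 70 °C) then forms the C4–N bond and should give 11. Ring A is bought instead of built, and steps 5 and 6 follow unchanged.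

Step 6. What may go wrong:
- palladium may insert into the aryl or indolyl C–Br bonds;
- the free indole N–H may be N-arylated, leading to oligomers;
- the palladium amide may form slowly at the hindered diarylamine nitrogen.

Fallback without a transition metal, setting out from 12 and returning at 13: Cs2CO3 in DMSO at 80–100 °C should eliminate HBr from the dibromoolefin to give 3,5-dibromo-N-[4-bromo-2-(bromoethynyl)phenyl]-7-methoxy-1H-indol-4-amine F3. Its caesium anilide should add 5-endo-dig to the bromine-bearing alkyne carbon and, after protonation at C3', give 13. N-sulfonyl analogues are known to close to 2-bromoindoles this way. No metal is present that could touch the other C–Br bonds.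

Step 5. What may go wrong:
- the electron-rich aminoindole may be oxidized instead of substituted;
- a second bromine may enter at C2 or on the other aryl ring;
- the N–H 3-bromoindole may decompose on handling.

Fallback with a deactivated pyrrole ring, setting out from 11 and returning at 12: Boc2O/DMAP in MeCN should give tert-butyl 4-{[4-bromo-2-(2,2-dibromoethenyl)phenyl]amino}-7-methoxy-1H-indole-1-carboxylate F4. NBS should then brominate C5 first (ortho to the diarylamine N–H) and C3 second, giving tert-butyl 3,5-dibromo-4-{[4-bromo-2-(2,2-dibromoethenyl)phenyl]amino}-7-methoxy-1H-indole-1-carboxylate F5. The carbamate keeps the 3-bromoindole stable until K2CO3 in MeOH releases 12 directly before step 6.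

Further compounds
F1 | step 4 | 4-bromo-7-methoxy-1H-indole | COc1ccc(Br)c2cc[nH]c12
F2 | step 4 | 7-methoxy-4-(4,4,5,5-tetramethyl-1,3,2-dioxaborolan-2-yl)-1H-indole | COc1ccc(B2OC(C)(C)C(C)(C)O2)c2cc[nH]c12
F3 | step 6 | 3,5-dibromo-N-[4-bromo-2-(bromoethynyl)phenyl]-7-methoxy-1H-indol-4-amine | COc1cc(Br)c(Nc2ccc(Br)cc2C#CBr)c2c(Br)c[nH]c12
F4 | step 5 | tert-butyl 4-{[4-bromo-2-(2,2-dibromoethenyl)phenyl]amino}-7-methoxy-1H-indole-1-carboxylate | COc1ccc(Nc2ccc(Br)cc2C=C(Br)Br)c2ccn(C(=O)OC(C)(C)C)c12
F5 | step 5 | tert-butyl 3,5-dibromo-4-{[4-bromo-2-(2,2-dibromoethenyl)phenyl]amino}-7-methoxy-1H-indole-1-carboxylate | COc1cc(Br)c(Nc2ccc(Br)cc2C=C(Br)Br)c2c(Br)cn(C(=O)OC(C)(C)C)c12
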